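**Plan**

- Retrosynthesis: the cyclohexadienone ring is opened first, by a retro-Claisen cut between the acetyl-bearing ring carbon and the enol carbon beside the quaternary centre. This gives a linear methyl 3,5,7-trioxooctanoate carrying C(Me)(geranyl) at C2 and the chromenylmethyl group at C4.
- Enabling feature: that ring is a 2-acetylcyclohexane-1,3,5-trione, held out of aromaticity by its quaternary carbon. Its other five ring carbons are carbonyl/enol carbons or the doubly activated carbons between them, so it is the Claisen-folded form of a tetraketide ester.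
- Further cuts: ArCH2–C4 (ortho-quinone methide + 1,3-diketone), C3–C4 (acid chloride + kinetic enolate of 4-methoxypent-3-en-2-one, whose enol ether masks the C7 carbonyl and silences C6), and geranyl–C2 (malonate alkylation).
- Forward order: aromatic ring (phloroglucinol), then the pyran ring (propargyl Claisen/oxa-6π), then union of the masked chain at the methylene bridge, unmasking, and the cyclohexadienone ring closed last.
- Stereochemistry: the single quaternary stereocentre comes from enzymatic desymmetrisation of prochiral dimethyl geranyl(methyl)malonate. The acid arm becomes the enol carbon next to the bridge and the ester arm becomes the Claisen acceptor. The centre has no alpha-hydrogen and is carried through unchanged.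

Key step: step 11

Assumption: pig liver esterase is taken to show with the geranyl substrate the same sense of enantiotopic-group selection as with long-chain 2-alkyl-2-methylmalonates, giving the (R)-half ester. The (R) descriptor of the target refers to the enol tautomer drawn.

**Route**

Step 1
Reactants: 1 dimethyl 2-methylpropanedioate; 2 geranyl bromide
Product: 3 dimethyl 2-[(2E)-3,7-dimethylocta-2,6-dien-1-yl]-2-methylpropanedioate
Conditions: NaH, THF, 0 °C; then 2, 0 °C → rt
Reagents that add atoms: none
Why: Malonate alkylation (SN2) of the sodium enolate by the primary allylic bromide should go at the unhindered CH2 end and gives a prochiral diester with two enantiotopic ester groups, so no stereocentre is set here.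

Step 2
Reactants: 3 dimethyl 2-[(2E)-3,7-dimethylocta-2,6-dien-1-yl]-2-methylpropanedioate
Product: 4 (2R,4E)-2-(methoxycarbonyl)-2,5,9-trimethyldeca-4,8-dienoic acid
Conditions: pig liver esterase, 0.1 M phosphate buffer pH 7.5, DMSO (10% v/v), rt, pH-stat with 1 M NaOH; then 1 M HCl to pH 2, EtOAc
Reagents that add atoms: water, O
Why: Enzymatic desymmetrisation (enantiotopic-group-selective ester hydrolysis) of a prochiral 2,2-disubstituted malonate should cleave one of the two methyl esters and so set the quaternary stereocentre, the (R)-half ester being expected by analogy with long-chain 2-alkyl-2-methylmalonates, while the untouched ester is kept as the later Claisen acceptor.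

Step 3
Reactants: 5 pentane-2,4-dione
Product: 6 (3E)-4-methoxypent-3-en-2-one
Conditions: HC(OMe)3, TsOH·H2O (cat.), MeOH, rt → 55 °C; distillation
Reagents that add atoms: trimethyl orthoformate, COC(OC)OC
Why: Acid-catalysed enol ether formation (ketalisation by the orthoester, then loss of methanol) should give the conjugated (E)-vinylogous ester, in which one carbonyl of acetylacetone is masked and the central carbon is no longer an active methylene.

Step 4
Reactants: 4 (2R,4E)-2-(methoxycarbonyl)-2,5,9-trimethyldeca-4,8-dienoic acid; 6 (3E)-4-methoxypent-3-en-2-one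
Product: 8 methyl (2R,6E)-2-[(2E)-3,7-dimethylocta-2,6-dien-1-yl]-7-methoxy-2-methyl-3,5-dioxooct-6-enoate, via acid chloride 7 (not isolated)
Conditions: 4, 1-chloro-N,N,2-trimethylprop-1-en-1-amine, CH2Cl2, 0 °C → rt; solution added to the lithium enolate of 6 [6 (2.2 equiv), LiN(SiMe3)2 (2.2 equiv), THF, −78 °C], −78 → −40 °C; aq. NH4Cl
Reagents that add atoms: none
Why: C-Acylation of a kinetic ketone enolate by an acid chloride (crossed Claisen-type acylation): the amide base removes the alpha-prime methyl proton of the vinylogous ester, the acid chloride (no alpha-hydrogen, hence no ketene and no epimerisation) reacts far faster than the neopentyl methyl ester on the same carbon, and the second equivalent of enolate takes up the acidic 1,3-diketone product.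

Step 5
Reactants: 9 phloroglucinol; 10 butanoyl chloride
Product: 11 1-(2,4,6-trihydroxyphenyl)butan-1-one
Conditions: AlCl3, PhNO2, 0 → 60 °C; then ice/1 M HCl
Reagents that add atoms: none
Why: Friedel–Crafts acylation of the very electron-rich triol should stop at the mono-ketone because the first acyl group deactivates the ring.

Step 6
Reactants: 11 1-(2,4,6-trihydroxyphenyl)butan-1-one; 12 3-chloro-3-methylbut-1-yne
Product: 13 1-{2,6-dihydroxy-4-[(2-methylbut-3-yn-2-yl)oxy]phenyl}butan-1-one
Conditions: DBU, CuCl2·2H2O (cat.), MeCN, 0 °C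
Reagents that add atoms: none
Why: Copper-catalysed O-propargylation (Williamson-type etherification with a tertiary propargylic chloride) should take place at the 4-OH, which is para to the acyl group, not hydrogen-bonded to the ketone and the most acidic hydroxyl.

Step 7
Reactants: 13 1-{2,6-dihydroxy-4-[(2-methylbut-3-yn-2-yl)oxy]phenyl}butan-1-one
Product: 14 1-(5,7-dihydroxy-2,2-dimethyl-2H-chromen-6-yl)butan-1-one
Conditions: PhNEt2, 160 °C
Reagents that add atoms: none
Why: Aromatic propargyl Claisen rearrangement, followed by enolisation, 1,5-hydrogen shift and oxa-6π electrocyclisation, should give the 2,2-dimethyl-2H-chromene; the two ortho positions are equivalent and the ring oxygen is by construction the former 4-O, which fixes the 6-acyl-5,7-dihydroxy pattern.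

Step 8
Reactants: 14 1-(5,7-dihydroxy-2,2-dimethyl-2H-chromen-6-yl)butan-1-one
Product: 15 1-{8-[(dimethylamino)methyl]-5,7-dihydroxy-2,2-dimethyl-2H-chromen-6-yl}butan-1-one
Conditions: dimethyl(methylidene)ammonium iodide, CH2Cl2, 0 °C → rt; aq. NaHCO3
Reagents that add atoms: dimethyl(methylidene)ammonium iodide, C=[N+](C)C.[I-]
Why: Mannich aminomethylation (electrophilic aromatic substitution by the preformed iminium ion) can only occur at C8, the single free and doubly activated aromatic position.

Step 9
Reactants: 15 1-{8-[(dimethylamino)methyl]-5,7-dihydroxy-2,2-dimethyl-2H-chromen-6-yl}butan-1-one; 8 methyl (2R,6E)-2-[(2E)-3,7-dimethylocta-2,6-dien-1-yl]-7-methoxy-2-methyl-3,5-dioxooct-6-enoate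
Product: 18 methyl (2R,6E)-4-[(6-butanoyl-5,7-dihydroxy-2,2-dimethyl-2H-chromen-8-yl)methyl]-2-[(2E)-3,7-dimethylocta-2,6-dien-1-yl]-7-methoxy-2-methyl-3,5-dioxooct-6-enoate, via benzylic trimethylammonium iodide 16 (not isolated), via ortho-quinone methide 17 (not isolated)
Conditions: MeI (1.0 equiv), THF, rt, then evaporate; added in portions to 8, K2CO3, MeCN, 0 °C → rt
Reagents that add atoms: none
Why: N-Methylation turns the amine into a leaving group, mild base then releases trimethylamine to give the ortho-quinone methide, and Michael addition of the 1,3-diketone through its only active methylene (C4; C6 is a vinylic CH of the enol ether) forms the ArCH2–C bond and restores the aromatic ring; the new C4 centre is enolisable and of no consequence.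

Step 10
Reactants: 18 methyl (2R,6E)-4-[(6-butanoyl-5,7-dihydroxy-2,2-dimethyl-2H-chromen-8-yl)methyl]-2-[(2E)-3,7-dimethylocta-2,6-dien-1-yl]-7-methoxy-2-methyl-3,5-dioxooct-6-enoate
Product: 19 methyl (2R)-4-[(6-butanoyl-5,7-dihydroxy-2,2-dimethyl-2H-chromen-8-yl)methyl]-2-[(2E)-3,7-dimethylocta-2,6-dien-1-yl]-2-methyl-3,5,7-trioxooctanoate
Conditions: 0.5 M HCl, THF–H2O, 0 °C → rt; product used crude
Reagents that add atoms: water, O
Why: Acid-catalysed hydrolysis of the β-methoxy enone (vinylogous ester hydrolysis) should be much faster under dilute aqueous acid than any change at the geranyl or chromene double bonds and frees the third carbonyl, so that C6 becomes a doubly activated methylene.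

Step 11
Reactants: 19 methyl (2R)-4-[(6-butanoyl-5,7-dihydroxy-2,2-dimethyl-2H-chromen-8-yl)methyl]-2-[(2E)-3,7-dimethylocta-2,6-dien-1-yl]-2-methyl-3,5,7-trioxooctanoate
Product: 20 (4R)-2-acetyl-6-[(6-butanoyl-5,7-dihydroxy-2,2-dimethyl-2H-chromen-8-yl)methyl]-4-[(2E)-3,7-dimethylocta-2,6-dien-1-yl]-3,5-dihydroxy-4-methylcyclohexa-2,5-dien-1-one
Conditions: NaOMe (6 equiv), MeOH, 0 °C → rt; then cold 1 M HCl to pH 3
Reagents that add atoms: none
Why: Dieckmann-type intramolecular Claisen condensation, closest in kind to the alkoxide-induced Claisen folding of 3,5,7-trioxo esters into acylphloroglucinols: methoxide forms the enolate of the C5/C7 β-diketone (the most acidic site, since the C3/C5 unit is substituted at C4), its central carbon C6 adds to the ester carbonyl C1, methoxide is expelled and the product is trapped at once as the stabilised 2-acyl-1,3,5-trione anion, which makes the closure irreversible. The six-membered carbocycle forms by a 6-exo-trig (enolexo) C-acylation that creates the C6–C1 bond. No stereocentre is formed; the quaternary carbon C2 has no alpha-hydrogen and cannot epimerise, so the (R) configuration from step 2 is kept, and the C4 epimers converge because C4 becomes an enol carbon. The step needs C6 to react instead of the terminal methyl C8, and Claisen instead of aldol: attack of C8 on C1 would give an eight-membered ring, an aldol of C8 onto the neopentyl C3 ketone would need a dianion that methoxide does not form, and O-acylation to the enol lactone is reversed by methoxide, while only C-acylation ends in the stable anion. The free phenols ride through as phenoxides and any hemiketal between the 7-OH and a chain carbonyl reopens in base; acidification should give the enolised dienone tautomer drawn for 20.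

**Compound list**

1 | dimethyl 2-methylpropanedioate | COC(=O)C(C)C(=O)OC | starting material
2 | geranyl bromide, (2E)-1-bromo-3,7-dimethylocta-2,6-diene | BrC/C=C(\C)CCC=C(C)C | starting material
3 | dimethyl 2-[(2E)-3,7-dimethylocta-2,6-dien-1-yl]-2-methylpropanedioate | COC(=O)C(C)(C/C=C(\C)CCC=C(C)C)C(=O)OC | intermediate
4 | (2R,4E)-2-(methoxycarbonyl)-2,5,9-trimethyldeca-4,8-dienoic acid | OC(=O)[C@@](C)(C/C=C(\C)CCC=C(C)C)C(=O)OC | intermediate
5 | pentane-2,4-dione | CC(=O)CC(C)=O | starting material
6 | (3E)-4-methoxypent-3-en-2-one | CO/C(C)=C/C(C)=O | intermediate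
7 | methyl (2S,4E)-2-(chlorocarbonyl)-2,5,9-trimethyldeca-4,8-dienoate (same spatial arrangement as 4) | ClC(=O)[C@@](C)(C/C=C(\C)CCC=C(C)C)C(=O)OC | intermediate (not isolated)
8 | methyl (2R,6E)-2-[(2E)-3,7-dimethylocta-2,6-dien-1-yl]-7-methoxy-2-methyl-3,5-dioxooct-6-enoate | CO/C(C)=C/C(=O)CC(=O)[C@@](C)(C/C=C(\C)CCC=C(C)C)C(=O)OC | intermediate
9 | phloroglucinol | Oc1cc(O)cc(O)c1 | starting material
10 | butanoyl chloride | CCCC(Cl)=O | starting material
11 | 1-(2,4,6-trihydroxyphenyl)butan-1-one | CCCC(=O)c1c(O)cc(O)cc1O | intermediate
12 | 3-chloro-3-methylbut-1-yne | CC(C)(Cl)C#C | starting material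
13 | 1-{2,6-dihydroxy-4-[(2-methylbut-3-yn-2-yl)oxy]phenyl}butan-1-one | CCCC(=O)c1c(O)cc(OC(C)(C)C#C)cc1O | intermediate
14 | 1-(5,7-dihydroxy-2,2-dimethyl-2H-chromen-6-yl)butan-1-one | CCCC(=O)c1c(O)cc2OC(C)(C)C=Cc2c1O | intermediate
15 | 1-{8-[(dimethylamino)methyl]-5,7-dihydroxy-2,2-dimethyl-2H-chromen-6-yl}butan-1-one | CCCC(=O)c1c(O)c(CN(C)C)c2OC(C)(C)C=Cc2c1O | intermediate
16 | (6-butanoyl-5,7-dihydroxy-2,2-dimethyl-2H-chromen-8-yl)-N,N,N-trimethylmethanaminium iodide | CCCC(=O)c1c(O)c(C[N+](C)(C)C)c2OC(C)(C)C=Cc2c1O.[I-] | intermediate (not isolated)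
17 | 6-butanoyl-5-hydroxy-2,2-dimethyl-8-methylidene-2H-chromen-7(8H)-one (ortho-quinone methide) | CCCC(=O)C1=C(O)C2=C(OC(C)(C)C=C2)C(=C)C1=O | intermediate (not isolated)
18 | methyl (2R,6E)-4-[(6-butanoyl-5,7-dihydroxy-2,2-dimethyl-2H-chromen-8-yl)methyl]-2-[(2E)-3,7-dimethylocta-2,6-dien-1-yl]-7-methoxy-2-methyl-3,5-dioxooct-6-enoate (C4 epimers and enol forms) | CO/C(C)=C/C(=O)C(Cc1c(O)c(C(=O)CCC)c(O)c2C=CC(C)(C)Oc12)C(=O)[C@@](C)(C/C=C(\C)CCC=C(C)C)C(=O)OC | intermediate
19 | methyl (2R)-4-[(6-butanoyl-5,7-dihydroxy-2,2-dimethyl-2H-chromen-8-yl)methyl]-2-[(2E)-3,7-dimethylocta-2,6-dien-1-yl]-2-methyl-3,5,7-trioxooctanoate (C4 epimers and enol forms) | CC(=O)CC(=O)C(Cc1c(O)c(C(=O)CCC)c(O)c2C=CC(C)(C)Oc12)C(=O)[C@@](C)(C/C=C(\C)CCC=C(C)C)C(=O)OC | intermediate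
20 | (4R)-2-acetyl-6-[(6-butanoyl-5,7-dihydroxy-2,2-dimethyl-2H-chromen-8-yl)methyl]-4-[(2E)-3,7-dimethylocta-2,6-dien-1-yl]-3,5-dihydroxy-4-methylcyclohexa-2,5-dien-1-one | CCCC(=O)c1c(O)c2c(c(CC3=C(O)[C@@](C)(C/C=C(\C)CCC=C(C)C)C(O)=C(C(C)=O)C3=O)c1O)OC(C)(C)C=C2 | target

**Summary**

Total step count: 11. Longest linear sequence: 7 steps (steps 5, 6, 7, 8, 9, 10, 11, from phloroglucinol). The chain branch (steps 1, 2, 4) and step 3 converge at steps 4 and 9.

**Steps most likely to fail, with fallbacks**

Step 11. The Claisen closure onto the neopentyl ester may be slow enough that base-induced retro-Michael loss of the chromenylmethyl unit from C4, or cleavage of the chain, overtakes it. The fallback reverses the order of ring closure and fragment union. It sets out from 8: dilute aqueous HCl in THF should hydrolyse the enol ether to methyl (2R)-2-[(2E)-3,7-dimethylocta-2,6-dien-1-yl]-2-methyl-3,5,7-trioxooctanoate F1. NaOMe in MeOH should then close the unencumbered chain by the same Claisen condensation to (4R)-2-acetyl-4-[(2E)-3,7-dimethylocta-2,6-dien-1-yl]-3,5-dihydroxy-4-methylcyclohexa-2,5-dien-1-one F2, which has a single nucleophilic ring CH. Michael addition of F2 to the ortho-quinone methide 17, released from 16 with K2CO3 in MeCN as in step 9, is the classical methylene bridging of an acylfilicinic acid and comes back to the route at 20.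

Step 10. Instead of simple hydrolysis, the enolised diketone may cyclise onto the vinylogous ester with loss of methanol (4-pyranone formation), or the 7-OH may form a hemiketal that dehydrates. The fallback makes the over-cyclised form the intended mask. It sets out from 18: a catalytic amount of camphorsulfonic acid in CH2Cl2 should drive the O-cyclisation fully to methyl (2R,4E)-2-{3-[(6-butanoyl-5,7-dihydroxy-2,2-dimethyl-2H-chromen-8-yl)methyl]-6-methyl-4-oxo-4H-pyran-2-yl}-2,5,9-trimethyldeca-4,8-dienoate F3, a stable compound with no C4 stereocentre. Ba(OH)2 in aqueous dioxane should then open the pyranone by hydroxide addition (the classical pyranone-to-1,3,5-triketone unmasking) to the polyanion of 19, which closes by the Claisen condensation in the same flask. Acidification comes back to the route at 20.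

Step 2. The esterase may discriminate the enantiotopic esters poorly, or in the opposite sense, with the bulky branched geranyl chain. The fallback replaces desymmetrisation by classical resolution. It sets out from 3: one equivalent of KOH in MeOH should give racemic 2-(methoxycarbonyl)-2,5,9-trimethyldeca-4,8-dienoic acid F4. Fractional crystallisation with 1-phenylethylamine (whichever enantiomer gives the less soluble salt of the (R)-acid) should give the 1-phenylethylammonium salt of the (R)-acid F5. Acidification and extraction come back to the route at 4.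

Further compounds
F1 | step 11 | methyl (2R)-2-[(2E)-3,7-dimethylocta-2,6-dien-1-yl]-2-methyl-3,5,7-trioxooctanoate | CC(=O)CC(=O)CC(=O)[C@@](C)(C/C=C(\C)CCC=C(C)C)C(=O)OC
F2 | step 11 | (4R)-2-acetyl-4-[(2E)-3,7-dimethylocta-2,6-dien-1-yl]-3,5-dihydroxy-4-methylcyclohexa-2,5-dien-1-one | O=C1C=C(O)[C@@](C)(C/C=C(\C)CCC=C(C)C)C(O)=C1C(C)=O
F3 | step 10 | methyl (2R,4E)-2-{3-[(6-butanoyl-5,7-dihydroxy-2,2-dimethyl-2H-chromen-8-yl)methyl]-6-methyl-4-oxo-4H-pyran-2-yl}-2,5,9-trimethyldeca-4,8-dienoate | CC1=CC(=O)C(Cc2c(O)c(C(=O)CCC)c(O)c3C=CC(C)(C)Oc23)=C(O1)[C@@](C)(C/C=C(\C)CCC=C(C)C)C(=O)OC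
F4 | step 2 | racemic (4E)-2-(methoxycarbonyl)-2,5,9-trimethyldeca-4,8-dienoic acid | OC(=O)C(C)(C/C=C(\C)CCC=C(C)C)C(=O)OC
F5 | step 2 | 1-phenylethylammonium (2R,4E)-2-(methoxycarbonyl)-2,5,9-trimethyldeca-4,8-dienoate (configuration of the amine not encoded in the SMILES) | [O-]C(=O)[C@@](C)(C/C=C(\C)CCC=C(C)C)C(=O)OC.CC([NH3+])c1ccccc1
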